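## Retrosynthetic overview

1. Feature: ring A is a resorcinol dimethyl ether (OMe at C3 and C5, H at C4 and C6). Its two carbon substituents sit on neighbouring atoms, the 2-(ring B)ethyl chain at C1 and the ring C benzyl group at C2, and C2 lies next to the C3 oxygen. A vinylketene supplies C3, C6, C1 and C2 of this pattern, and an ynol ether supplies C4 and C5.
2. End game: the phenols of rings B and C come from benzyl ethers by hydrogenolysis, and the C3 methyl ether comes from a C3 phenol by O-methylation.
3. Key disconnection: ring A ⇒ a 3,4-disubstituted cyclobutenone plus methoxyacetylene (bonds C3–C4, C5–C6 and C2–C3).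
4. Cyclobutenone ⇒ [2+2] of the keteniminium salt of a 3-arylpropanamide (ring C) with a 4-arylbut-1-yne (ring B). The butyne ⇒ a benzylic bromide plus lithiated 1-(trimethylsilyl)propyne.
5. Ring order: rings B and C are bought, the four-membered ring is made first, and it is then expanded to ring A.

Key step: step 7

Remark: the target has no stereocentre, so the single stereocentre of the cyclobutenone is carried as a racemate and disappears on aromatisation. Ring A is numbered C1 (arylethyl), C2 (benzyl), C3 (OMe), C4 (H), C5 (OMe), C6 (H).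

## Route

Step 1
Reactants: 1 3-(4-hydroxyphenyl)propanoic acid
Product: 3 3-[4-(benzyloxy)phenyl]propanoic acid, via sodium 3-[4-(benzyloxy)phenyl]propanoate 2 (not isolated)
Conditions: BnBr (1.1 equiv), NaOH (2.3 equiv), EtOH/H2O, reflux; then aq HCl to pH 2
Reagents that add atoms: benzyl bromide BrCc1ccccc1; sodium hydroxide [Na+].[OH-] (sodium of 2 only)
Why: Williamson ether synthesis, in which the phenoxide of the dianion is far more nucleophilic than the carboxylate and any benzyl ester that forms is saponified in the hot alkaline medium, so acidification should give the mono-O-benzyl acid.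

Step 2
Reactants: 3 3-[4-(benzyloxy)phenyl]propanoic acid
Product: 5 3-[4-(benzyloxy)phenyl]-N,N-dimethylpropanamide, via acid chloride 4 (not isolated)
Conditions: (COCl)2, DMF (cat.), CH2Cl2, 0 °C → rt; concentrate; then Me2NH (2 M in THF, 3 equiv), CH2Cl2, 0 °C → rt
Reagents that add atoms: dimethylamine CNC; oxalyl chloride ClC(=O)C(Cl)=O (chlorine of 4 only)
Why: DMF-catalysed acyl chloride formation followed by aminolysis (nucleophilic acyl substitution), and the aryl benzyl ether is inert to both operations.

Step 3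
Reactants: 6 1-(trimethylsilyl)propyne; 7 3-(benzyloxy)benzyl bromide
Product: 9 {4-[3-(benzyloxy)phenyl]but-1-yn-1-yl}trimethylsilane, via 3-lithio-1-(trimethylsilyl)propyne 8 (not isolated)
Conditions: 6 (1.2 equiv), n-BuLi (1.15 equiv), THF, −78 → −20 °C; then 7, −78 °C → rt
Reagents that add atoms: n-butyllithium [Li]CCCC (lithium of 8 only)
Why: SN2 alkylation of a silyl-capped propargyllithium by a benzylic bromide, in which the silyl group blocks the acetylenic terminus and directs C–C bond formation to the propargylic carbon instead of the allenyl position.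

Step 4
Reactants: 9 {4-[3-(benzyloxy)phenyl]but-1-yn-1-yl}trimethylsilane
Product: 10 1-(benzyloxy)-3-(but-3-yn-1-yl)benzene
Conditions: K2CO3 (cat.), MeOH/THF, rt
Reagents that add atoms: none
Why: Base-catalysed methanolytic protodesilylation of an alkynylsilane, mild enough to leave the benzyl ether untouched.

Step 5
Reactants: 5 3-[4-(benzyloxy)phenyl]-N,N-dimethylpropanamide; 10 1-(benzyloxy)-3-(but-3-yn-1-yl)benzene
Product: 14 racemic 4-[4-(benzyloxy)benzyl]-3-{2-[3-(benzyloxy)phenyl]ethyl}cyclobut-2-en-1-one, via O-triflyliminium triflate 11 (not isolated), via keteniminium triflate 12 (not isolated), via cyclobuteniminium triflate 13 (not isolated)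
Conditions: Tf2O (1.1 equiv), CH2Cl2, −15 °C; then 10 (1.5 equiv) and 2,4,6-collidine (1.1 equiv, slow addition), reflux (40 °C); then sat. aq NaHCO3, rt
Reagents that add atoms: water O (carbonyl oxygen of 14); triflic anhydride O=S(=O)(OS(=O)(=O)C(F)(F)F)C(F)(F)F (triflyl and triflate groups of 11 to 13 only)
Why: Keteniminium–alkyne [2+2] cycloaddition after electrophilic amide activation, in which the central keteniminium carbon bonds to the unsubstituted alkyne carbon because positive charge builds up on the substituted one, so the arylethyl group lands at C3 and the benzyl group at C4 (new stereocentre, formed as a racemate) before hydrolysis at room temperature frees the heat-sensitive enone.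

Step 6
Reactants: 15 chloroacetaldehyde dimethyl acetal
Product: 17 methoxyacetylene, via sodium methoxyacetylide 16 (not isolated)
Conditions: NaNH2 (3.1 equiv), liq. NH3, −33 °C; NH3 evaporated; cold sat. aq NaCl; distilled into a −78 °C trap and kept as a cold toluene solution
Reagents that add atoms: sodium amide [Na+].[NH2-] (sodium of 16 only)
Why: Twofold β-elimination (loss of MeOH, then of HCl), the classical alkoxyacetylene synthesis from chloroacetals, with the third equivalent of base holding the product as its non-volatile sodium acetylide until the aqueous quench.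

Step 7
Reactants: 14 racemic 4-[4-(benzyloxy)benzyl]-3-{2-[3-(benzyloxy)phenyl]ethyl}cyclobut-2-en-1-one; 17 methoxyacetylene
Product: 22 2-[4-(benzyloxy)benzyl]-3-{2-[3-(benzyloxy)phenyl]ethyl}-5-methoxyphenol, via vinylketene 18 (not isolated), via alkenylcyclobutenone 19 (not isolated), via dienylketene 20 (not isolated), via cyclohexadienone 21 (not isolated)
Conditions: 17 (3 equiv), toluene (0.5 M), sealed heavy-walled tube, 80 °C, then 120 °C
Reagents that add atoms: none
Why: Danheiser benzannulation, a cascade of four pericyclic events that begins when 14 opens by conrotatory four-electron cleavage of its C(=O)–C4 bond, the C4 benzyl group turning outward, to give the (E)-vinylketene 18, which has no cis alkyl C–H available for a 1,5-hydrogen shift. The ketene C=C of 18 adds [2+2] to 17 (new ring A bonds C3–C4 and C5–C6) to give the 4-alkenyl-3-methoxycyclobutenone 19, which opens reversibly at the higher temperature to the dienylketene 20. Ring A is closed by six-electron disrotatory electrocyclisation of 20 (bond C2–C3, ketene carbon onto the benzyl-bearing alkene terminus), and the cyclohexa-2,4-dienone 21 tautomerises irreversibly to the phenol 22, which drains the earlier equilibria. The closest known reaction type is the thermal benzannulation of alkyl-substituted cyclobutenones with alkoxyacetylenes to resorcinol monoethers. The one selectivity needed is the orientation of the ketene–alkyne [2+2]: oxygen donation makes the unsubstituted carbon of 17 nucleophilic, so it bonds to the electrophilic ketene carbonyl carbon and puts OMe at C5, meta to the new C3 hydroxyl, while the adjacency of arylethyl (C1) and benzyl (C2) is already built into C3 and C4 of 14. No stereocentre survives, since those of 14, 19 and 21 are erased on aromatisation, and 17 has no β-hydrogen in its alkyl group, so it cannot fragment to ketene by retro-ene loss of an alkene at these temperatures.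

Step 8
Reactants: 22 2-[4-(benzyloxy)benzyl]-3-{2-[3-(benzyloxy)phenyl]ethyl}-5-methoxyphenol
Product: 23 2-[4-(benzyloxy)benzyl]-1-{2-[3-(benzyloxy)phenyl]ethyl}-3,5-dimethoxybenzene
Conditions: MeI (2 equiv), K2CO3 (2 equiv), acetone, reflux
Reagents that add atoms: iodomethane CI
Why: Williamson O-methylation of the only free phenol, for which the ortho benzyl group is no serious steric obstacle to so small an electrophile.

Step 9
Reactants: 23 2-[4-(benzyloxy)benzyl]-1-{2-[3-(benzyloxy)phenyl]ethyl}-3,5-dimethoxybenzene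
Product: 24 Gymcononopin D, 3-{2-[2-(4-hydroxybenzyl)-3,5-dimethoxyphenyl]ethyl}phenol
Conditions: H2 (1 atm), Pd/C (10 wt% Pd on carbon), EtOAc/MeOH, rt
Reagents that add atoms: none
Why: Catalytic hydrogenolysis of both benzylic C–O bonds, under which the diarylmethane and bibenzyl C–C bonds and the methyl ethers are not reduced.

## Compound list

| No. | Name | SMILES | Role |
|---|---|---|---|
| 1 | 3-(4-hydroxyphenyl)propanoic acid | OC(=O)CCc1ccc(O)cc1 | starting material |
| 2 | sodium 3-[4-(benzyloxy)phenyl]propanoate | [Na+].[O-]C(=O)CCc1ccc(OCc2ccccc2)cc1 | intermediate |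
| 3 | 3-[4-(benzyloxy)phenyl]propanoic acid | OC(=O)CCc1ccc(OCc2ccccc2)cc1 | intermediate |
| 4 | 3-[4-(benzyloxy)phenyl]propanoyl chloride | ClC(=O)CCc1ccc(OCc2ccccc2)cc1 | intermediate |
| 5 | 3-[4-(benzyloxy)phenyl]-N,N-dimethylpropanamide | CN(C)C(=O)CCc1ccc(OCc2ccccc2)cc1 | intermediate |
| 6 | 1-(trimethylsilyl)propyne | CC#C[Si](C)(C)C | starting material |
| 7 | 3-(benzyloxy)benzyl bromide | BrCc1cccc(OCc2ccccc2)c1 | starting material |
| 8 | 3-lithio-1-(trimethylsilyl)propyne | [Li]CC#C[Si](C)(C)C | intermediate |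
| 9 | {4-[3-(benzyloxy)phenyl]but-1-yn-1-yl}trimethylsilane | C[Si](C)(C)C#CCCc1cccc(OCc2ccccc2)c1 | intermediate |
| 10 | 1-(benzyloxy)-3-(but-3-yn-1-yl)benzene | C#CCCc1cccc(OCc2ccccc2)c1 | intermediate |
| 11 | N-{3-[4-(benzyloxy)phenyl]-1-[(trifluoromethanesulfonyl)oxy]propylidene}-N-methylmethanaminium triflate | C[N+](C)=C(CCc1ccc(OCc2ccccc2)cc1)OS(=O)(=O)C(F)(F)F.[O-]S(=O)(=O)C(F)(F)F | intermediate |
| 12 | N-{3-[4-(benzyloxy)phenyl]prop-1-en-1-ylidene}-N-methylmethanaminium triflate (keteniminium salt) | C[N+](C)=C=CCc1ccc(OCc2ccccc2)cc1.[O-]S(=O)(=O)C(F)(F)F | intermediate |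
| 13 | racemic N-(4-[4-(benzyloxy)benzyl]-3-{2-[3-(benzyloxy)phenyl]ethyl}cyclobut-2-en-1-ylidene)-N-methylmethanaminium triflate | C[N+](C)=C1C=C(CCc2cccc(OCc3ccccc3)c2)C1Cc1ccc(OCc2ccccc2)cc1.[O-]S(=O)(=O)C(F)(F)F | intermediate |
| 14 | racemic 4-[4-(benzyloxy)benzyl]-3-{2-[3-(benzyloxy)phenyl]ethyl}cyclobut-2-en-1-one | O=C1C=C(CCc2cccc(OCc3ccccc3)c2)C1Cc1ccc(OCc2ccccc2)cc1 | intermediate |
| 15 | chloroacetaldehyde dimethyl acetal (2-chloro-1,1-dimethoxyethane) | COC(CCl)OC | starting material |
| 16 | sodium methoxyacetylide | [Na+].[C-]#COC | intermediate |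
| 17 | methoxyacetylene | COC#C | intermediate |
| 18 | (3E)-5-[4-(benzyloxy)phenyl]-3-{2-[3-(benzyloxy)phenyl]ethyl}penta-1,3-dien-1-one (vinylketene) | O=C=C/C(CCc1cccc(OCc2ccccc2)c1)=C/Cc1ccc(OCc2ccccc2)cc1 | intermediate |
| 19 | racemic 4-{(2E)-1-[4-(benzyloxy)phenyl]-5-[3-(benzyloxy)phenyl]pent-2-en-3-yl}-3-methoxycyclobut-2-en-1-one | O=C1C=C(OC)C1/C(CCc1cccc(OCc2ccccc2)c1)=C/Cc1ccc(OCc2ccccc2)cc1 | intermediate |
| 20 | (3E,5E)-7-[4-(benzyloxy)phenyl]-5-{2-[3-(benzyloxy)phenyl]ethyl}-3-methoxyhepta-1,3,5-trien-1-one (dienylketene; ketene arm and alkenyl arm cis on the central double bond) | O=C=C/C(OC)=C\C(CCc1cccc(OCc2ccccc2)c1)=C\Cc1ccc(OCc2ccccc2)cc1 | intermediate |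
| 21 | racemic 6-[4-(benzyloxy)benzyl]-5-{2-[3-(benzyloxy)phenyl]ethyl}-3-methoxycyclohexa-2,4-dien-1-one | O=C1C=C(OC)C=C(CCc2cccc(OCc3ccccc3)c2)C1Cc1ccc(OCc2ccccc2)cc1 | intermediate |
| 22 | 2-[4-(benzyloxy)benzyl]-3-{2-[3-(benzyloxy)phenyl]ethyl}-5-methoxyphenol | COc1cc(O)c(Cc2ccc(OCc3ccccc3)cc2)c(CCc2cccc(OCc3ccccc3)c2)c1 | intermediate |
| 23 | 2-[4-(benzyloxy)benzyl]-1-{2-[3-(benzyloxy)phenyl]ethyl}-3,5-dimethoxybenzene | COc1cc(CCc2cccc(OCc3ccccc3)c2)c(Cc2ccc(OCc3ccccc3)cc2)c(OC)c1 | intermediate |
| 24 | Gymcononopin D, 3-{2-[2-(4-hydroxybenzyl)-3,5-dimethoxyphenyl]ethyl}phenol | COc1cc(CCc2cccc(O)c2)c(Cc2ccc(O)cc2)c(OC)c1 | target |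

## Step count and risks

Total step count: 9.
Longest linear sequence: 6 steps (1, 2, 5, 7, 8, 9, or equally 3, 4, 5, 7, 8, 9).

Three steps most likely to fail:

1. **Step 7.** The vinylketene may be consumed by dimerisation or by O-acylation of the phenol as it forms. The ynol ether may polymerise on heating, or the cascade may stall before the second ring opening.
   - The fallback sets out from 7 and comes back at 24. It takes ring A from the aromatic pool instead of building it.
   - Arbuzov reaction of 7 with P(OEt)3 should give diethyl [3-(benzyloxy)benzyl]phosphonate F1.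
   - Horner–Wadsworth–Emmons olefination of commercial 2-bromo-3,5-dimethoxybenzaldehyde (NaH, THF) should give 1-{(E)-2-[3-(benzyloxy)phenyl]ethenyl}-2-bromo-3,5-dimethoxybenzene F2.
   - Bromine–lithium exchange (n-BuLi, THF, −78 °C) gives (2-{(E)-2-[3-(benzyloxy)phenyl]ethenyl}-4,6-dimethoxyphenyl)lithium F3.
   - F3 adds to commercial 4-(benzyloxy)benzaldehyde (NH4Cl quench) to give racemic [4-(benzyloxy)phenyl](2-{(E)-2-[3-(benzyloxy)phenyl]ethenyl}-4,6-dimethoxyphenyl)methanol F4.
   - H2 over Pd/C in EtOAc/AcOH should saturate the stilbene, remove the doubly benzylic hydroxyl and cleave both benzyl ethers, which gives 24.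

2. **Step 5.** The aldoketeniminium salt may self-condense with unreacted amide. The activated amide may close by Friedel–Crafts reaction onto ring C. The electron-rich ring B may intercept the developing vinyl-cation character of the alkyne carbon.
   - The fallback sets out from 4 and comes back at 14. It avoids cationic intermediates.
   - Slow addition of Et3N to 4 and commercial ethoxyacetylene in Et2O generates [4-(benzyloxy)benzyl]ketene F5, which is trapped by [2+2] cycloaddition as racemic 4-[4-(benzyloxy)benzyl]-3-ethoxycyclobut-2-en-1-one F6.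
   - In parallel, Appel bromination (CBr4, PPh3) of commercial 2-[3-(benzyloxy)phenyl]ethanol gives 1-(benzyloxy)-3-(2-bromoethyl)benzene F7. Mg in THF converts F7 into 2-[3-(benzyloxy)phenyl]ethylmagnesium bromide F8.
   - 1,2-Addition of F8 to F6 gives 4-[4-(benzyloxy)benzyl]-1-{2-[3-(benzyloxy)phenyl]ethyl}-3-ethoxycyclobut-2-en-1-ol F9 (racemic, mixture of diastereomers, both of which converge).
   - Dilute aqueous HCl converts F9 into 14 with carbonyl transposition and loss of ethanol.

3. **Step 6.** The very volatile alkyne may be lost during isolation and transfer, and it may polymerise on storage.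
   - The fallback sets out from 15 and comes back at 22. It replaces the gas-like reagent by a distillable silylated surrogate.
   - LiNEt2 (3 equiv, THF, −78 → 0 °C) converts 15 into lithium methoxyacetylide F10, which is silylated in the same flask with excess Me3SiCl to (methoxyethynyl)trimethylsilane F11.
   - Benzannulation of 14 with F11 under the conditions of step 7 has the same polarity control: the silyl-bearing carbon bonds to the ketene carbonyl carbon. It should give 2-[4-(benzyloxy)benzyl]-3-{2-[3-(benzyloxy)phenyl]ethyl}-5-methoxy-6-(trimethylsilyl)phenol F12.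
   - Ipso-protodesilylation of this very electron-rich arylsilane (CF3CO2H, CH2Cl2, 0 °C) gives 22.

## Further compounds

F1 | step 7 | diethyl [3-(benzyloxy)benzyl]phosphonate | CCOP(=O)(Cc1cccc(OCc2ccccc2)c1)OCC
F2 | step 7 | 1-{(E)-2-[3-(benzyloxy)phenyl]ethenyl}-2-bromo-3,5-dimethoxybenzene | COc1cc(OC)c(Br)c(/C=C/c2cccc(OCc3ccccc3)c2)c1
F3 | step 7 | (2-{(E)-2-[3-(benzyloxy)phenyl]ethenyl}-4,6-dimethoxyphenyl)lithium | COc1cc(OC)c([Li])c(/C=C/c2cccc(OCc3ccccc3)c2)c1
F4 | step 7 | racemic [4-(benzyloxy)phenyl](2-{(E)-2-[3-(benzyloxy)phenyl]ethenyl}-4,6-dimethoxyphenyl)methanol | COc1cc(OC)c(C(O)c2ccc(OCc3ccccc3)cc2)c(/C=C/c2cccc(OCc3ccccc3)c2)c1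
F5 | step 5 | [4-(benzyloxy)benzyl]ketene | O=C=CCc1ccc(OCc2ccccc2)cc1
F6 | step 5 | racemic 4-[4-(benzyloxy)benzyl]-3-ethoxycyclobut-2-en-1-one | CCOC1=CC(=O)C1Cc1ccc(OCc2ccccc2)cc1
F7 | step 5 | 1-(benzyloxy)-3-(2-bromoethyl)benzene | BrCCc1cccc(OCc2ccccc2)c1
F8 | step 5 | 2-[3-(benzyloxy)phenyl]ethylmagnesium bromide | Br[Mg]CCc1cccc(OCc2ccccc2)c1
F9 | step 5 | 4-[4-(benzyloxy)benzyl]-1-{2-[3-(benzyloxy)phenyl]ethyl}-3-ethoxycyclobut-2-en-1-ol (racemic, mixture of diastereomers) | CCOC1=CC(O)(CCc2cccc(OCc3ccccc3)c2)C1Cc1ccc(OCc2ccccc2)cc1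
F10 | step 6 | lithium methoxyacetylide | [Li]C#COC
F11 | step 6 | (methoxyethynyl)trimethylsilane | COC#C[Si](C)(C)C
F12 | step 6 | 2-[4-(benzyloxy)benzyl]-3-{2-[3-(benzyloxy)phenyl]ethyl}-5-methoxy-6-(trimethylsilyl)phenol | COc1cc(CCc2cccc(OCc3ccccc3)c2)c(Cc2ccc(OCc3ccccc3)cc2)c(O)c1[Si](C)(C)C
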